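**Retrosynthetic overview**

1. The target is epirobinetinidol-(4β→8)-epirobinetinidol-(4α→8)-epicatechin; the last step is hydrogenolysis of a tetradeca-O-benzyl precursor.
2. Key disconnection: ring C of the middle unit is cut at O1–C8a and C4–C4a. This releases ring A of the middle unit as a 2-substituted cyclohexane-1,3-dione (top unit already on C8) and a β-hydroxy ketone that carries ring B, C2–C3–C4 and the epicatechin unit.
3. Enabling feature: ring A of the middle unit is a 5-deoxy (resorcinol) ring with oxygen on C7 and C8a, the top unit on C8 between them and only hydrogen on C5 and C6. It is therefore the aromatised form of a dione in which C8a is a carbonyl carbon open to O1, C4a is an α-methylene that can attack C4, and C5/C6 supply the hydrogens that a C4 ketone lacks.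
4. Fragments: one Evans glycolate aldol sets C2/C3 of both robinetinidol units. The top unit is closed by aryl Grignard addition and copper-catalysed O-arylation, then joined to cyclohexane-1,3-dione at C4 (3,4-trans). The bottom unit comes from (−)-epicatechin by C8 lithiation.
5. Ring order: ring C of the top unit (step 7), then ring C of the middle unit together with aromatisation of its ring A (step 13); the rings of the bottom unit are bought.

Key step: step 13

Remark on the chemistry: the carbinol configuration at C4 of 14 and 15 is immaterial because that carbon is ionised in step 8; 3-bromo-4-iodophenol, 3,4,5-tris(benzyloxy)benzaldehyde and (−)-epicatechin are taken as commercial.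

**Route**

Step 1
Reactants: 1 (S)-4-benzyloxazolidin-2-one; 2 (benzyloxy)acetyl chloride
Product: 4 (S)-4-benzyl-3-[(benzyloxy)acetyl]oxazolidin-2-one, via lithium amide 3 (not isolated)
Conditions: n-BuLi, THF, −78 °C; then 2, −78 → 0 °C
Reagents that add atoms: none
Why: N-acylation of the lithiated Evans auxiliary by an acid chloride is standard and leaves the auxiliary stereocentre untouched.

Step 2
Reactants: 4 (S)-4-benzyl-3-[(benzyloxy)acetyl]oxazolidin-2-one; 5 3,4,5-tris(benzyloxy)benzaldehyde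
Product: 7 (S)-4-benzyl-3-[(2S,3R)-2-(benzyloxy)-3-hydroxy-3-[3,4,5-tris(benzyloxy)phenyl]propanoyl]oxazolidin-2-one, via boron enolate 6 (not isolated)
Conditions: Bu2BOTf, Et3N, CH2Cl2, −78 → 0 °C; 5, −78 → 0 °C; H2O2, MeOH, pH 7 buffer
Reagents that add atoms: none
Why: Evans syn-glycolate aldol reaction, in which the Z-boron enolate reacts through a closed chair transition state on the face away from the benzyl group of the auxiliary and should set both new centres (2S,3R, benzyloxy and hydroxyl syn), the future C3 and C2 of a 2,3-cis flavan.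

Step 3
Reactants: 7 (S)-4-benzyl-3-[(2S,3R)-2-(benzyloxy)-3-hydroxy-3-[3,4,5-tris(benzyloxy)phenyl]propanoyl]oxazolidin-2-one
Product: 8 (2S,3R)-2-(benzyloxy)-3-hydroxy-N-methoxy-N-methyl-3-[3,4,5-tris(benzyloxy)phenyl]propanamide
Conditions: MeNHOMe·HCl, AlMe3, CH2Cl2, −10 °C → rt
Reagents that add atoms: N,O-dimethylhydroxylamine hydrochloride, CNOC.Cl
Why: Aluminium-amide transamidation of a β-hydroxy acyl oxazolidinone to the Weinreb amide is reliable, should not epimerise the α-centre and returns the auxiliary.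

Step 4
Reactants: 9 3-bromo-4-iodophenol
Product: 10 4-(benzyloxy)-2-bromo-1-iodobenzene
Conditions: BnBr, K2CO3, DMF, rt
Reagents that add atoms: benzyl bromide, BrCc1ccccc1
Why: Williamson etherification of the phenol.

Step 5
Reactants: 10 4-(benzyloxy)-2-bromo-1-iodobenzene; 8 (2S,3R)-2-(benzyloxy)-3-hydroxy-N-methoxy-N-methyl-3-[3,4,5-tris(benzyloxy)phenyl]propanamide
Product: 13 (2S,3R)-2-(benzyloxy)-1-[4-(benzyloxy)-2-bromophenyl]-3-hydroxy-3-[3,4,5-tris(benzyloxy)phenyl]propan-1-one, via aryl Grignard reagent 11 (not isolated), via chloromagnesium alkoxide 12 (not isolated)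
Conditions: 10, i-PrMgCl·LiCl, THF, −40 °C; 8, i-PrMgCl, THF, −40 °C; combine, −40 → 0 °C; aq NH4Cl
Reagents that add atoms: none
Why: Iodine–magnesium exchange is selective for the iodide over the bromide, and the Grignard reagent should add once to the Weinreb amide (chelated tetrahedral intermediate) whose hydroxyl is masked as its magnesium alkoxide, so the ketone should form without epimerisation or retro-aldol cleavage.

Step 6
Reactants: 13 (2S,3R)-2-(benzyloxy)-1-[4-(benzyloxy)-2-bromophenyl]-3-hydroxy-3-[3,4,5-tris(benzyloxy)phenyl]propan-1-one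
Product: 14 (1R,2S,3R)-2-(benzyloxy)-1-[4-(benzyloxy)-2-bromophenyl]-3-[3,4,5-tris(benzyloxy)phenyl]propane-1,3-diol
Conditions: Me4NBH(OAc)3, MeCN/AcOH, −30 °C
Reagents that add atoms: none
Why: Evans–Saksena reduction, in which hydride is delivered intramolecularly from the alkoxyborohydride formed at the β-hydroxyl and should give the 1,3-anti diol.

Step 7
Reactants: 14 (1R,2S,3R)-2-(benzyloxy)-1-[4-(benzyloxy)-2-bromophenyl]-3-[3,4,5-tris(benzyloxy)phenyl]propane-1,3-diol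
Product: 15 (2R,3R,4R)-3,7-bis(benzyloxy)-2-[3,4,5-tris(benzyloxy)phenyl]chroman-4-ol
Conditions: CuI (10 mol%), 3,4,7,8-tetramethyl-1,10-phenanthroline (20 mol%), Cs2CO3, PhMe, 110 °C
Reagents that add atoms: none
Why: Intramolecular Ullmann-type O-arylation closes ring C of the top unit (only the hydroxyl next to the trioxygenated ring can form a six-membered ring), and because the C2–O bond is not broken the syn aldol pair becomes the 2,3-cis pair.

Step 8
Reactants: 15 (2R,3R,4R)-3,7-bis(benzyloxy)-2-[3,4,5-tris(benzyloxy)phenyl]chroman-4-ol; 16 cyclohexane-1,3-dione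
Product: 17 2-[(2R,3R,4S)-3,7-bis(benzyloxy)-2-[3,4,5-tris(benzyloxy)phenyl]chroman-4-yl]cyclohexane-1,3-dione
Conditions: 16 (3 equiv), BF3·OEt2 (0.3 equiv), CH2Cl2/THF, −20 → 0 °C
Reagents that add atoms: none
Why: Friedel–Crafts-type dehydrative alkylation of a 1,3-dicarbonyl compound, in which the C4 benzylic cation (stabilised by O1 and the 7-benzyloxy group) is taken up by C2 of the dione enol (an O-alkylated enol ether would re-ionise) from the face anti to the axial 3-benzyloxy group, which should set the 3,4-trans (4β) centre.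

Step 9
Reactants: 18 (−)-epicatechin
Product: 19 5,7,3',4'-tetra-O-benzyl-(−)-epicatechin
Conditions: BnBr, K2CO3, DMF, rt
Reagents that add atoms: benzyl bromide, BrCc1ccccc1
Why: Williamson etherification of the four phenols, the secondary alcohol not being ionised by K2CO3.

Step 10
Reactants: 19 5,7,3',4'-tetra-O-benzyl-(−)-epicatechin
Product: 20 8-bromo-5,7,3',4'-tetra-O-benzyl-(−)-epicatechin
Conditions: NBS, CH2Cl2, −40 °C → rt
Reagents that add atoms: N-bromosuccinimide, O=C1CCC(=O)N1Br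
Why: Electrophilic aromatic bromination should go to C8, the more reactive of the two free positions of the phloroglucinol-type ring A of benzylated flavan-3-ols.

Step 11
Reactants: 20 8-bromo-5,7,3',4'-tetra-O-benzyl-(−)-epicatechin
Product: 22 8-bromo-3,5,7,3',4'-penta-O-benzyl-(−)-epicatechin, via sodium alkoxide 21 (not isolated)
Conditions: NaH, DMF, 0 °C; BnBr, rt
Reagents that add atoms: benzyl bromide, BrCc1ccccc1
Why: Williamson etherification of the secondary alkoxide, which keeps this hydroxyl out of the condensation of step 13.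

Step 12
Reactants: 22 8-bromo-3,5,7,3',4'-penta-O-benzyl-(−)-epicatechin; 8 (2S,3R)-2-(benzyloxy)-3-hydroxy-N-methoxy-N-methyl-3-[3,4,5-tris(benzyloxy)phenyl]propanamide
Product: 25 (2S,3R)-2-(benzyloxy)-1-[(2R,3R)-3,5,7-tris(benzyloxy)-2-[3,4-bis(benzyloxy)phenyl]chroman-8-yl]-3-hydroxy-3-[3,4,5-tris(benzyloxy)phenyl]propan-1-one, via aryllithium 23 (not isolated), via bromomagnesium alkoxide 24 (not isolated)
Conditions: 22, t-BuLi (2 equiv), THF, −78 °C; 8, MeMgBr (1 equiv), THF, −78 °C; combine, −78 → −20 °C; aq NH4Cl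
Reagents that add atoms: none
Why: Bromine–lithium exchange at C8 of benzylated flavan-3-ols followed by single addition to a Weinreb amide, whose hydroxyl is first masked as the bromomagnesium alkoxide by MeMgBr (methane leaves the flask, so no aryllithium is spent on the hydroxyl and the tighter magnesium alkoxide resists retro-aldol cleavage), should give the β-hydroxy ketone that holds C2–C3–C4 of the middle unit with C4 at the ketone level.

Step 13
Reactants: 17 2-[(2R,3R,4S)-3,7-bis(benzyloxy)-2-[3,4,5-tris(benzyloxy)phenyl]chroman-4-yl]cyclohexane-1,3-dione; 25 (2S,3R)-2-(benzyloxy)-1-[(2R,3R)-3,5,7-tris(benzyloxy)-2-[3,4-bis(benzyloxy)phenyl]chroman-8-yl]-3-hydroxy-3-[3,4,5-tris(benzyloxy)phenyl]propan-1-one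
Product: 28 3,7,3',4',5'-penta-O-benzyl-epirobinetinidol-(4β→8)-3,3',4',5'-tetra-O-benzyl-epirobinetinidol-(4α→8)-3,5,7,3',4'-penta-O-benzyl-epicatechin, via vinylogous ester 26 (not isolated), via dienone 27 (not isolated)
Conditions: TsOH·H2O (0.2 equiv), benzene, Dean–Stark, 80 °C
Reagents that add atoms: none
Why: Proposed new method: acid should condense the C2 hydroxyl of 25 with either of the two equivalent carbonyl groups of 17 to the vinylogous ester 26 (O1–C8a), whose dienol then attacks the protonated C4 ketone through its γ-carbon C4a and loses water to give dienone 27, and enolisation towards C6, protonation at C4 and loss of a proton from C5 finally aromatise ring A, the whole being redox-neutral because the dione brings the two hydrogens that the C4 ketone lacks. The closest known reaction types are the acid-catalysed formation of 3-alkoxycyclohex-2-enones from cyclohexane-1,3-diones and alcohols, the cyclodehydrating aldol step of a Robinson annulation and the isoaromatisation of 4-alkylidenecyclohex-2-enones to para-substituted phenols, which have not been joined on a 2-substituted dione. Ring C of the middle unit closes in a 6-(enolendo)-exo-trig aldol mode, and no other ring is closed (ring A is only aromatised). C2 and C3 come unchanged from 25 (O1 keeps its bond to C2, so the syn aldol pair becomes 2,3-cis), and the one new stereocentre, C4, is set last by protonation of the C4=C4a bond anti to the pseudoaxial 3-benzyloxy group, which should leave the epicatechin unit cis to both neighbours (4α). The step needs C–C bond formation at C4a and not at C8, which the top unit on C8 secures because an aldol there gives a quaternary carbinol that cannot dehydrate and reverts, and it needs O1–C8a formation without ionisation at C2, which the weakly stabilised 3,4,5-tris(benzyloxy)benzylic position with its β-oxygen secures. All equilibria before 27 are drained by the irreversible aromatisation.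

Step 14
Reactants: 28 3,7,3',4',5'-penta-O-benzyl-epirobinetinidol-(4β→8)-3,3',4',5'-tetra-O-benzyl-epirobinetinidol-(4α→8)-3,5,7,3',4'-penta-O-benzyl-epicatechin
Product: 29 epirobinetinidol-(4β→8)-epirobinetinidol-(4α→8)-epicatechin (CNP0115797.2)
Conditions: H2 (1 atm), Pd(OH)2/C, THF/MeOH/H2O, rt
Reagents that add atoms: none
Why: Hydrogenolysis should remove all fourteen benzyl ethers (phenolic and secondary alkyl) without touching the stereocentres or the interflavan bonds.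

**Compound list**

1 | (S)-4-benzyloxazolidin-2-one | O=C1N[C@@H](Cc2ccccc2)CO1 | starting material
2 | (benzyloxy)acetyl chloride | O=C(Cl)COCc1ccccc1 | starting material
3 | N-lithio-(S)-4-benzyloxazolidin-2-one | [Li]N1C(=O)OC[C@@H]1Cc1ccccc1 | intermediate (not isolated)
4 | (S)-4-benzyl-3-[(benzyloxy)acetyl]oxazolidin-2-one | O=C(COCc1ccccc1)N1C(=O)OC[C@@H]1Cc1ccccc1 | intermediate
5 | 3,4,5-tris(benzyloxy)benzaldehyde | O=Cc1cc(OCc2ccccc2)c(OCc2ccccc2)c(OCc2ccccc2)c1 | starting material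
6 | (Z)-dibutylboron enolate of 4 | CCCCB(CCCC)O/C(=C\OCc1ccccc1)N1C(=O)OC[C@@H]1Cc1ccccc1 | intermediate (not isolated)
7 | (S)-4-benzyl-3-[(2S,3R)-2-(benzyloxy)-3-hydroxy-3-[3,4,5-tris(benzyloxy)phenyl]propanoyl]oxazolidin-2-one | O[C@H](c8cc(OCc9ccccc9)c(OCc9ccccc9)c(OCc9ccccc9)c8)[C@H](OCc9ccccc9)C(=O)N1C(=O)OC[C@@H]1Cc1ccccc1 | intermediate
8 | (2S,3R)-2-(benzyloxy)-3-hydroxy-N-methoxy-N-methyl-3-[3,4,5-tris(benzyloxy)phenyl]propanamide | O[C@H](c8cc(OCc9ccccc9)c(OCc9ccccc9)c(OCc9ccccc9)c8)[C@H](OCc9ccccc9)C(=O)N(C)OC | intermediate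
9 | 3-bromo-4-iodophenol | Oc1ccc(I)c(Br)c1 | starting material
10 | 4-(benzyloxy)-2-bromo-1-iodobenzene | Ic1ccc(OCc2ccccc2)cc1Br | intermediate
11 | [4-(benzyloxy)-2-bromophenyl]magnesium chloride | Cl[Mg]c1ccc(OCc2ccccc2)cc1Br | intermediate (not isolated)
12 | chloromagnesium alkoxide of 8 | Cl[Mg]O[C@H](c8cc(OCc9ccccc9)c(OCc9ccccc9)c(OCc9ccccc9)c8)[C@H](OCc9ccccc9)C(=O)N(C)OC | intermediate (not isolated)
13 | (2S,3R)-2-(benzyloxy)-1-[4-(benzyloxy)-2-bromophenyl]-3-hydroxy-3-[3,4,5-tris(benzyloxy)phenyl]propan-1-one | O[C@H](c8cc(OCc9ccccc9)c(OCc9ccccc9)c(OCc9ccccc9)c8)[C@H](OCc9ccccc9)C(=O)c1ccc(OCc9ccccc9)cc1Br | intermediate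
14 | (1R,2S,3R)-2-(benzyloxy)-1-[4-(benzyloxy)-2-bromophenyl]-3-[3,4,5-tris(benzyloxy)phenyl]propane-1,3-diol | O[C@H](c8cc(OCc9ccccc9)c(OCc9ccccc9)c(OCc9ccccc9)c8)[C@H](OCc9ccccc9)[C@H](O)c1ccc(OCc9ccccc9)cc1Br | intermediate
15 | (2R,3R,4R)-3,7-bis(benzyloxy)-2-[3,4,5-tris(benzyloxy)phenyl]chroman-4-ol | O(Cc9ccccc9)c1ccc2c(c1)O[C@H](c8cc(OCc9ccccc9)c(OCc9ccccc9)c(OCc9ccccc9)c8)[C@H](OCc9ccccc9)[C@@H]2O | intermediate
16 | cyclohexane-1,3-dione | O=C1CCCC(=O)C1 | starting material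
17 | 2-[(2R,3R,4S)-3,7-bis(benzyloxy)-2-[3,4,5-tris(benzyloxy)phenyl]chroman-4-yl]cyclohexane-1,3-dione | O(Cc9ccccc9)c1ccc2c(c1)O[C@H](c8cc(OCc9ccccc9)c(OCc9ccccc9)c(OCc9ccccc9)c8)[C@H](OCc9ccccc9)[C@H]2C1C(=O)CCCC1=O | intermediate
18 | (−)-epicatechin, (2R,3R) | Oc1cc(O)c2c(c1)O[C@H](c1ccc(O)c(O)c1)[C@H](O)C2 | starting material
19 | 5,7,3',4'-tetra-O-benzyl-(−)-epicatechin | O(Cc9ccccc9)c1cc(OCc9ccccc9)c2c(c1)O[C@H](c8ccc(OCc9ccccc9)c(OCc9ccccc9)c8)[C@H](O)C2 | intermediate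
20 | 8-bromo-5,7,3',4'-tetra-O-benzyl-(−)-epicatechin | O(Cc9ccccc9)c1cc(OCc9ccccc9)c2c(c1Br)O[C@H](c8ccc(OCc9ccccc9)c(OCc9ccccc9)c8)[C@H](O)C2 | intermediate
21 | sodium 3-alkoxide of 20 | O(Cc9ccccc9)c1cc(OCc9ccccc9)c2c(c1Br)O[C@H](c8ccc(OCc9ccccc9)c(OCc9ccccc9)c8)[C@H](O[Na])C2 | intermediate (not isolated)
22 | 8-bromo-3,5,7,3',4'-penta-O-benzyl-(−)-epicatechin | O(Cc9ccccc9)c1cc(OCc9ccccc9)c2c(c1Br)O[C@H](c8ccc(OCc9ccccc9)c(OCc9ccccc9)c8)[C@H](OCc9ccccc9)C2 | intermediate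
23 | 8-lithio-3,5,7,3',4'-penta-O-benzyl-(−)-epicatechin | O(Cc9ccccc9)c1cc(OCc9ccccc9)c2c(c1[Li])O[C@H](c8ccc(OCc9ccccc9)c(OCc9ccccc9)c8)[C@H](OCc9ccccc9)C2 | intermediate (not isolated)
24 | bromomagnesium alkoxide of 8 | Br[Mg]O[C@H](c8cc(OCc9ccccc9)c(OCc9ccccc9)c(OCc9ccccc9)c8)[C@H](OCc9ccccc9)C(=O)N(C)OC | intermediate (not isolated)
25 | (2S,3R)-2-(benzyloxy)-1-[(2R,3R)-3,5,7-tris(benzyloxy)-2-[3,4-bis(benzyloxy)phenyl]chroman-8-yl]-3-hydroxy-3-[3,4,5-tris(benzyloxy)phenyl]propan-1-one | O[C@H](c8cc(OCc9ccccc9)c(OCc9ccccc9)c(OCc9ccccc9)c8)[C@H](OCc9ccccc9)C(=O)c1c(OCc9ccccc9)cc(OCc9ccccc9)c2c1O[C@H](c8ccc(OCc9ccccc9)c(OCc9ccccc9)c8)[C@H](OCc9ccccc9)C2 | intermediate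
26 | vinylogous ester: 2-[(2R,3R,4R)-3,7-bis(benzyloxy)-2-[3,4,5-tris(benzyloxy)phenyl]chroman-4-yl]-3-{(1R,2S)-2-(benzyloxy)-3-oxo-3-[(2R,3R)-3,5,7-tris(benzyloxy)-2-[3,4-bis(benzyloxy)phenyl]chroman-8-yl]-1-[3,4,5-tris(benzyloxy)phenyl]propoxy}cyclohex-2-en-1-one | O(Cc9ccccc9)c1ccc2c(c1)O[C@H](c8cc(OCc9ccccc9)c(OCc9ccccc9)c(OCc9ccccc9)c8)[C@H](OCc9ccccc9)[C@H]2C1=C(O[C@H](c8cc(OCc9ccccc9)c(OCc9ccccc9)c(OCc9ccccc9)c8)[C@H](OCc9ccccc9)C(=O)c3c(OCc9ccccc9)cc(OCc9ccccc9)c4c3O[C@H](c8ccc(OCc9ccccc9)c(OCc9ccccc9)c8)[C@H](OCc9ccccc9)C4)CCCC1=O | intermediate (not isolated)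
27 | dienone: (2R,3R)-3-(benzyloxy)-2-[3,4,5-tris(benzyloxy)phenyl]-2,3,5,6-tetrahydro-7H-chromen-7-one with C4=C4a and C8=C8a double bonds, the penta-O-benzyl-epicatechin-8-yl group on C4 and the top flavan-4-yl group on C8 | O(Cc9ccccc9)c1ccc2c(c1)O[C@H](c8cc(OCc9ccccc9)c(OCc9ccccc9)c(OCc9ccccc9)c8)[C@H](OCc9ccccc9)[C@H]2C1=C3O[C@H](c8cc(OCc9ccccc9)c(OCc9ccccc9)c(OCc9ccccc9)c8)[C@H](OCc9ccccc9)C(c4c(OCc9ccccc9)cc(OCc9ccccc9)c5c4O[C@H](c8ccc(OCc9ccccc9)c(OCc9ccccc9)c8)[C@H](OCc9ccccc9)C5)=C3CCC1=O | intermediate (not isolated)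
28 | 3,7,3',4',5'-penta-O-benzyl-epirobinetinidol-(4β→8)-3,3',4',5'-tetra-O-benzyl-epirobinetinidol-(4α→8)-3,5,7,3',4'-penta-O-benzyl-epicatechin, 7-OH of the middle unit free (top 2R,3R,4R; middle 2R,3R,4S; bottom 2R,3R) | O(Cc9ccccc9)c1ccc2c(c1)O[C@H](c8cc(OCc9ccccc9)c(OCc9ccccc9)c(OCc9ccccc9)c8)[C@H](OCc9ccccc9)[C@H]2c1c(O)ccc2c1O[C@H](c8cc(OCc9ccccc9)c(OCc9ccccc9)c(OCc9ccccc9)c8)[C@H](OCc9ccccc9)[C@@H]2c1c(OCc9ccccc9)cc(OCc9ccccc9)c2c1O[C@H](c8ccc(OCc9ccccc9)c(OCc9ccccc9)c8)[C@H](OCc9ccccc9)C2 | intermediate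
29 | epirobinetinidol-(4β→8)-epirobinetinidol-(4α→8)-epicatechin (top 2R,3R,4R; middle 2R,3R,4S; bottom 2R,3R) | Oc1ccc2c(c1)O[C@H](c1cc(O)c(O)c(O)c1)[C@H](O)[C@H]2c1c(O)ccc2c1O[C@H](c1cc(O)c(O)c(O)c1)[C@H](O)[C@@H]2c1c(O)cc(O)c2c1O[C@H](c1ccc(O)c(O)c1)[C@H](O)C2 | target

**Summary and risks**

Total step count: 14. Longest linear sequence: 9 steps (1, 2, 3, 5, 6, 7, 8, 13, 14).

Steps most likely to fail:

Step 13. The intermolecular condensation of two hindered partners may be outrun by acid-induced dehydration or retro-aldol cleavage of 25 and by loss of the top unit from 17, and the last protonation may show poor facial selectivity. The fallback uses known reactions, sets out from 17 and comes back to the route at 29. Compound 17 is condensed with benzyl alcohol (TsOH, benzene, Dean–Stark) to the 3-benzyloxy enone F1, which is dehydrogenated to the phenol F2 [Pd(O2CCF3)2, 2-(dimethylamino)pyridine, TsOH, O2, DMSO, 80 °C]. Triflation (Tf2O, pyridine) gives the aryl triflate F3, and palladium-catalysed C–O coupling with alcohol 8 [Pd2(dba)3, t-BuBrettPhos, Cs2CO3, PhMe, 90 °C] should give the aryl ether F4 with retention at C2. Aryllithium 23 adds to the Weinreb amide of F4 to give the ketone F5. BF3·OEt2 (CH2Cl2, −40 °C) should close ring C by Friedel–Crafts hydroxyalkylation at C4a (para to the benzyloxy group, the other ortho position being blocked) to the tertiary carbinol F6, which is ionised and reduced in the same flask by Et3SiH from the face anti to the 3-benzyloxy group to the all-cis 7-O-benzyl ether F7. Hydrogenolysis under the conditions of step 14 then gives 29.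

Step 8. The cation may be captured on oxygen of the dione, lose a proton to the flav-3-ene, or be attacked with poor facial selectivity. The fallback sets out from 15 and comes back at 17. Methyl 5-oxohexanoate is converted into its kinetic silyl enol ether, methyl 5-[(trimethylsilyl)oxy]hex-5-enoate F8 [LiN(i-Pr)2, Me3SiCl, THF, −78 °C]. Mukaiyama-type alkylation of the C4 cation of 15 with F8 (BF3·OEt2, CH2Cl2, −78 °C) should give the δ-keto ester F9 with the side chain anti to the 3-benzyloxy group. Dieckmann-type Claisen cyclisation of F9 (KOt-Bu, THF) then builds the cyclohexane-1,3-dione ring onto the existing C–C bond and gives 17.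

Step 14. Cleavage of the three secondary benzyl ethers may stay incomplete, or the benzylic C2–O1 bonds may be hydrogenolysed during the long exposure. The fallback sets out from 28 and comes back at 29: debenzylation with BCl3 and pentamethylbenzene as cation scavenger (CH2Cl2, −78 °C), which needs no hydrogen and makes no new compound.

Further compounds
F1 | step 13 | 3-(benzyloxy)-2-[(2R,3R,4R)-3,7-bis(benzyloxy)-2-[3,4,5-tris(benzyloxy)phenyl]chroman-4-yl]cyclohex-2-en-1-one | O(Cc9ccccc9)c1ccc2c(c1)O[C@H](c8cc(OCc9ccccc9)c(OCc9ccccc9)c(OCc9ccccc9)c8)[C@H](OCc9ccccc9)[C@H]2C1=C(OCc9ccccc9)CCCC1=O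
F2 | step 13 | 3-(benzyloxy)-2-[(2R,3R,4R)-3,7-bis(benzyloxy)-2-[3,4,5-tris(benzyloxy)phenyl]chroman-4-yl]phenol | O(Cc9ccccc9)c1ccc2c(c1)O[C@H](c8cc(OCc9ccccc9)c(OCc9ccccc9)c(OCc9ccccc9)c8)[C@H](OCc9ccccc9)[C@H]2c1c(O)cccc1OCc9ccccc9
F3 | step 13 | 3-(benzyloxy)-2-[(2R,3R,4R)-3,7-bis(benzyloxy)-2-[3,4,5-tris(benzyloxy)phenyl]chroman-4-yl]phenyl trifluoromethanesulfonate | O(Cc9ccccc9)c1ccc2c(c1)O[C@H](c8cc(OCc9ccccc9)c(OCc9ccccc9)c(OCc9ccccc9)c8)[C@H](OCc9ccccc9)[C@H]2c1c(OS(=O)(=O)C(F)(F)F)cccc1OCc9ccccc9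
F4 | step 13 | aryl ether of 8: (2S,3R)-2-(benzyloxy)-3-{3-(benzyloxy)-2-[(2R,3R,4R)-3,7-bis(benzyloxy)-2-[3,4,5-tris(benzyloxy)phenyl]chroman-4-yl]phenoxy}-N-methoxy-N-methyl-3-[3,4,5-tris(benzyloxy)phenyl]propanamide | O(Cc9ccccc9)c1ccc2c(c1)O[C@H](c8cc(OCc9ccccc9)c(OCc9ccccc9)c(OCc9ccccc9)c8)[C@H](OCc9ccccc9)[C@H]2c1c(OCc9ccccc9)cccc1O[C@H](c8cc(OCc9ccccc9)c(OCc9ccccc9)c(OCc9ccccc9)c8)[C@H](OCc9ccccc9)C(=O)N(C)OC
F5 | step 13 | aryl ether ketone: the 3-O-aryl ether of 25 with the aryl group of F4 | O(Cc9ccccc9)c1ccc2c(c1)O[C@H](c8cc(OCc9ccccc9)c(OCc9ccccc9)c(OCc9ccccc9)c8)[C@H](OCc9ccccc9)[C@H]2c1c(OCc9ccccc9)cccc1O[C@H](c8cc(OCc9ccccc9)c(OCc9ccccc9)c(OCc9ccccc9)c8)[C@H](OCc9ccccc9)C(=O)c3c(OCc9ccccc9)cc(OCc9ccccc9)c4c3O[C@H](c8ccc(OCc9ccccc9)c(OCc9ccccc9)c8)[C@H](OCc9ccccc9)C4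
F6 | step 13 | tertiary C4 carbinol of the middle unit (4-hydroxy analogue of F7, either C4 epimer, not isolated) | O(Cc9ccccc9)c1ccc2c(c1)O[C@H](c8cc(OCc9ccccc9)c(OCc9ccccc9)c(OCc9ccccc9)c8)[C@H](OCc9ccccc9)[C@H]2c1c(OCc9ccccc9)ccc3c1O[C@H](c8cc(OCc9ccccc9)c(OCc9ccccc9)c(OCc9ccccc9)c8)[C@H](OCc9ccccc9)C3(O)c1c(OCc9ccccc9)cc(OCc9ccccc9)c2c1O[C@H](c8ccc(OCc9ccccc9)c(OCc9ccccc9)c8)[C@H](OCc9ccccc9)C2
F7 | step 13 | 7-O-benzyl ether of 28 (pentadeca-O-benzyl trimer) | O(Cc9ccccc9)c1ccc2c(c1)O[C@H](c8cc(OCc9ccccc9)c(OCc9ccccc9)c(OCc9ccccc9)c8)[C@H](OCc9ccccc9)[C@H]2c1c(OCc9ccccc9)ccc2c1O[C@H](c8cc(OCc9ccccc9)c(OCc9ccccc9)c(OCc9ccccc9)c8)[C@H](OCc9ccccc9)[C@@H]2c1c(OCc9ccccc9)cc(OCc9ccccc9)c2c1O[C@H](c8ccc(OCc9ccccc9)c(OCc9ccccc9)c8)[C@H](OCc9ccccc9)C2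
F8 | step 8 | methyl 5-[(trimethylsilyl)oxy]hex-5-enoate | COC(=O)CCCC(=C)O[Si](C)(C)C
F9 | step 8 | methyl 6-[(2R,3R,4S)-3,7-bis(benzyloxy)-2-[3,4,5-tris(benzyloxy)phenyl]chroman-4-yl]-5-oxohexanoate | O(Cc9ccccc9)c1ccc2c(c1)O[C@H](c8cc(OCc9ccccc9)c(OCc9ccccc9)c(OCc9ccccc9)c8)[C@H](OCc9ccccc9)[C@H]2CC(=O)CCCC(=O)OC
F0 | step 14 | none | none
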